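**Retrosynthetic overview**
- Octacosanolide 12 ⇐ hydrogenation of the 29-membered ene-lactone 11 ⇐ Ramberg–Bäcklund ring contraction (loss of SO2) of the 30-membered sulfone lactone 7.
- 7 ⇐ S-oxidation of thia-lactone 5 ⇐ intramolecular S-alkylation (S–C17 bond) of the open-chain bromo thiol ester 3 ⇐ esterification of 16-sulfanylhexadecanoic acid 1 with 12-bromododecan-1-ol 2.
- Feature used: the 29-membered ring (one lactone oxygen, one carbonyl carbon, 27 CH2) is a single unbranched chain with no substituent, stereocentre or second functional group. The C16–C17 bond (acid-chain numbering; ring atoms C17–C18 of the lactone) can therefore be replaced for a time by C16–S–C17.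
- Ring order: there is one ring. It is closed first as the 30-membered thia-lactone by C–S bond formation and then contracted by one atom to the 29-membered carbon chain.

Key step: step 4

Remark on the chemistry: the sulfur is carried in as the thiol of commercial 16-sulfanylhexadecanoic acid, so the ring closes by one intramolecular thiolate displacement under carbonate, without the hydroxide that a sulfide salt would bring to the ester. The target has no stereocentre, and the olefin geometry of 11 is left undefined because step 5 removes it.

**Route**

Step 1
Reactants: 1 16-sulfanylhexadecanoic acid; 2 12-bromododecan-1-ol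
Product: 3 12-bromododecyl 16-sulfanylhexadecanoate
Conditions: TsOH·H2O (cat.), toluene, reflux, Dean–Stark trap, N2
Reagents that add atoms: none
Why: Fischer esterification driven by azeotropic removal of water; the primary alcohol should out-compete the un-ionised thiol for the protonated acid, and without base neither the thiol nor the primary bromide should react.

Step 2
Reactants: 3 12-bromododecyl 16-sulfanylhexadecanoate
Product: 5 1-oxa-18-thiacyclotriacontan-2-one, via caesium thiolate 4 (not isolated)
Conditions: Cs2CO3 (1.5 equiv), degassed DMF, 55 °C, syringe-pump addition of 3 over 12–16 h (final about 5 mM), Ar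
Reagents that add atoms: none
Why: Caesium thiolate macrocyclisation, an intramolecular SN2 S-alkylation of the primary bromide that closes a strain-free 30-membered ring under pseudo-high dilution; the soft thiolate should attack sp3 carbon far faster than it attacks the ester.

Step 3
Reactants: 5 1-oxa-18-thiacyclotriacontan-2-one
Product: 7 1-oxa-18-thiacyclotriacontan-2-one 18,18-dioxide, via sulfoxide 6 (not isolated)
Conditions: mCPBA (2.3 equiv), CH2Cl2, 0 °C to rt; aq. Na2SO3/NaHCO3 wash
Reagents that add atoms: mCPBA (3-chloroperoxybenzoic acid), OOC(=O)c1cccc(Cl)c1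
Why: Two successive electrophilic oxygen transfers from the peracid to sulfur (sulfide to sulfoxide to sulfone); the lactone and the saturated chain are inert to mCPBA.

Step 4
Reactants: 7 1-oxa-18-thiacyclotriacontan-2-one 18,18-dioxide
Product: 11 1-oxacyclononacos-17-en-2-one (E/Z mixture), via 17-bromo sulfone 8 (not isolated), via 19-bromo sulfone 9 (not isolated), via episulfone 10 (not isolated)
Conditions: KOH on Al2O3 (excess), CBr2F2, t-BuOH/CH2Cl2, 0 °C to rt
Reagents that add atoms: none
Why: KOH on alumina should remove a proton from one of the two sulfone alpha-methylenes (ring atoms C17 or C19) and the carbanion should take bromine from CBr2F2 to give 8 or 9; a second deprotonation at the other alpha carbon then displaces bromide in a 1,3-elimination to episulfone 10, which loses SO2 cheletropically and leaves the ring olefin C17=C18 (C16=C17 of the acid chain). This is the Ramberg–Bäcklund reaction with in situ halogenation, a known way from cyclic sulfones to cyclic and macrocyclic alkenes. The only ring closed is the transient three-membered episulfone (3-exo-tet); its collapse contracts the 30-membered thia-lactone to the 29-membered lactone with one new carbon–carbon bond. No stereocentre remains, since the bromo carbon and both episulfone carbons end as sp2 centres, and the olefin geometry is irrelevant because step 5 saturates it. The step needs reaction at the sulfone alpha carbons and not at the lactone (alpha-deprotonation with bromination, or cleavage by hydroxide); this rests on the fast proton transfer from sulfone alpha C–H bonds (two such methylenes against one ester alpha-methylene of similar acidity, giving a localised carbanion), on the irreversible capture of that carbanion by CBr2F2, and on the solid-supported base in t-BuOH/CH2Cl2 at low temperature, which offers little free hydroxide to the ester. Both alpha carbons are unbranched CH2 groups, so either bromo regioisomer should give the same olefin, and the difluorocarbene left from the reagent should be consumed by the base and not by the product.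

Step 5
Reactants: 11 1-oxacyclononacos-17-en-2-one (E/Z mixture)
Product: 12 octacosanolide (1-oxacyclononacosan-2-one)
Conditions: H2 (1 atm), Pd/C (10 wt% Pd), EtOAc, rt
Reagents that add atoms: none
Why: Heterogeneous catalytic hydrogenation of an unhindered 1,2-disubstituted olefin; both olefin isomers should converge on the same saturated lactone and the ester is inert.

**Compound list**

1 | 16-sulfanylhexadecanoic acid (16-mercaptohexadecanoic acid) | OC(=O)CCCCCCCCCCCCCCCS | starting material
2 | 12-bromododecan-1-ol | OCCCCCCCCCCCCBr | starting material
3 | 12-bromododecyl 16-sulfanylhexadecanoate | SCCCCCCCCCCCCCCCC(=O)OCCCCCCCCCCCCBr | intermediate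
4 | caesium 16-[(12-bromododecyl)oxy]-16-oxohexadecane-1-thiolate (caesium thiolate of 3, not isolated) | [Cs+].[S-]CCCCCCCCCCCCCCCC(=O)OCCCCCCCCCCCCBr | intermediate
5 | 1-oxa-18-thiacyclotriacontan-2-one (30-membered thia-lactone) | O=C1CCCCCCCCCCCCCCCSCCCCCCCCCCCCO1 | intermediate
6 | 1-oxa-18-thiacyclotriacontan-2-one 18-oxide (racemic sulfoxide, not isolated) | O=C1CCCCCCCCCCCCCCCS(=O)CCCCCCCCCCCCO1 | intermediate
7 | 1-oxa-18-thiacyclotriacontan-2-one 18,18-dioxide (30-membered sulfone lactone) | O=C1CCCCCCCCCCCCCCCS(=O)(=O)CCCCCCCCCCCCO1 | intermediate
8 | 17-bromo-1-oxa-18-thiacyclotriacontan-2-one 18,18-dioxide (racemic, not isolated) | O=C1CCCCCCCCCCCCCCC(Br)S(=O)(=O)CCCCCCCCCCCCO1 | intermediate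
9 | 19-bromo-1-oxa-18-thiacyclotriacontan-2-one 18,18-dioxide (racemic regioisomer of 8, not isolated) | O=C1CCCCCCCCCCCCCCCS(=O)(=O)C(Br)CCCCCCCCCCCO1 | intermediate
10 | 13-oxa-30-thiabicyclo[27.1.0]triacontan-14-one 30,30-dioxide (episulfone, cis/trans mixture, racemic, not isolated) | O=C1CCCCCCCCCCCCCCC2C(CCCCCCCCCCCO1)S2(=O)=O | intermediate
11 | 1-oxacyclononacos-17-en-2-one (E/Z mixture) | O=C1CCCCCCCCCCCCCCC=CCCCCCCCCCCCO1 | intermediate
12 | octacosanolide (1-oxacyclononacosan-2-one) | O=C1CCCCCCCCCCCCCCCCCCCCCCCCCCCO1 | target

**Step count**
Total steps: 5. Longest linear sequence: 5.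

**Steps most likely to fail**

1. Step 4 (key step). The base and bromine source may act at the lactone instead of the sulfone: deprotonation and bromination at the ester alpha-methylene, or ring opening by hydroxide. Over-bromination at the sulfone alpha carbons is a further possible loss.
Fallback, from compound 5 back to compound 11: the halogen is placed before the base step, where only the sulfur-adjacent carbons can react. Sulfide 5 would be chlorinated with N-chlorosuccinimide in CCl4 at rt to 17-chloro-1-oxa-18-thiacyclotriacontan-2-one F1 and its regioisomer 19-chloro-1-oxa-18-thiacyclotriacontan-2-one F2. Without isolation, mCPBA in CH2Cl2 at 0 °C to rt would carry these through the sulfoxides 17-chloro-1-oxa-18-thiacyclotriacontan-2-one 18-oxide F3 and 19-chloro-1-oxa-18-thiacyclotriacontan-2-one 18-oxide F4 to the sulfones 17-chloro-1-oxa-18-thiacyclotriacontan-2-one 18,18-dioxide F5 and 19-chloro-1-oxa-18-thiacyclotriacontan-2-one 18,18-dioxide F6. Brief treatment with t-BuOK in THF at −78 to 0 °C (classical Ramberg–Bäcklund reaction of an alpha-chloro sulfone) should then pass through episulfone 10 to olefin 11. The lactone then meets only a hindered alkoxide, cold and briefly.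

2. Step 2. Intermolecular S-alkylation (oligomer formation) or oxidative coupling of the thiol may outrun the ring closure.
Fallback, from compounds 1 and 2 back to compound 5: the C–S bond is made intermolecularly and the same ring is closed at the ester bond instead. S-alkylation of 1 with 2 (NaOH, aqueous EtOH, 60 °C, N2; then HCl) should give 16-[(12-hydroxydodecyl)sulfanyl]hexadecanoic acid F7. Yamaguchi macrolactonisation follows: 2,4,6-trichlorobenzoyl chloride and Et3N in THF should give 16-[(12-hydroxydodecyl)sulfanyl]hexadecanoic 2,4,6-trichlorobenzoic anhydride F8, which is added slowly to DMAP in toluene at reflux to give thia-lactone 5.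

3. Step 1. The free thiol may take part during esterification: thioester formation, air oxidation, or slow S-alkylation by the bromide at reflux.
Fallback, from compound 1 back to compound 3: the thiol is masked as its disulfide. Oxidation of 1 with H2O2 and NaI (cat.) in EtOAc at rt should give 16,16'-disulfanediyldihexadecanoic acid F9. Double esterification with 2 (TsOH·H2O cat., toluene, Dean–Stark) should give bis(12-bromododecyl) 16,16'-disulfanediyldihexadecanoate F10. Reduction of the S–S bond with Zn dust and AcOH in THF should release two molecules of 3.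

**Further compounds**

F1 | step 4 | 17-chloro-1-oxa-18-thiacyclotriacontan-2-one (racemic) | O=C1CCCCCCCCCCCCCCC(Cl)SCCCCCCCCCCCCO1
F2 | step 4 | 19-chloro-1-oxa-18-thiacyclotriacontan-2-one (racemic) | O=C1CCCCCCCCCCCCCCCSC(Cl)CCCCCCCCCCCO1
F3 | step 4 | 17-chloro-1-oxa-18-thiacyclotriacontan-2-one 18-oxide (stereoisomer mixture) | O=C1CCCCCCCCCCCCCCC(Cl)S(=O)CCCCCCCCCCCCO1
F4 | step 4 | 19-chloro-1-oxa-18-thiacyclotriacontan-2-one 18-oxide (stereoisomer mixture) | O=C1CCCCCCCCCCCCCCCS(=O)C(Cl)CCCCCCCCCCCO1
F5 | step 4 | 17-chloro-1-oxa-18-thiacyclotriacontan-2-one 18,18-dioxide (racemic) | O=C1CCCCCCCCCCCCCCC(Cl)S(=O)(=O)CCCCCCCCCCCCO1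
F6 | step 4 | 19-chloro-1-oxa-18-thiacyclotriacontan-2-one 18,18-dioxide (racemic) | O=C1CCCCCCCCCCCCCCCS(=O)(=O)C(Cl)CCCCCCCCCCCO1
F7 | step 2 | 16-[(12-hydroxydodecyl)sulfanyl]hexadecanoic acid | OCCCCCCCCCCCCSCCCCCCCCCCCCCCCC(O)=O
F8 | step 2 | 16-[(12-hydroxydodecyl)sulfanyl]hexadecanoic 2,4,6-trichlorobenzoic anhydride | OCCCCCCCCCCCCSCCCCCCCCCCCCCCCC(=O)OC(=O)c1c(Cl)cc(Cl)cc1Cl
F9 | step 1 | 16,16'-disulfanediyldihexadecanoic acid | OC(=O)CCCCCCCCCCCCCCCSSCCCCCCCCCCCCCCCC(O)=O
F10 | step 1 | bis(12-bromododecyl) 16,16'-disulfanediyldihexadecanoate | BrCCCCCCCCCCCCOC(=O)CCCCCCCCCCCCCCCSSCCCCCCCCCCCCCCCC(=O)OCCCCCCCCCCCCBr
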